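**Strategy.** The target is an all-cis 2-aryl tetrahydrofuran lignan core extended by two trans-2-aryl-3-(hydroxymethyl)-2,3-dihydrobenzofurans. The route rests on the benzylic C2–O1 bond of the inner dihydrobenzofuran: C2 lies para to the oxygen of the outer benzofuran ring, so its carbinol ionises readily. Two Evans aldol reactions fix only C3 of each benzofuran. One acid treatment of the acyclic MOM/acetonide-protected polyol then frees three phenols and closes both five-membered rings, each phenol oxygen capturing its para-oxygen-stabilised benzylic cation trans to the adjacent hydroxymethyl group. The acid-labile tetrahydrofuran is built last, by aryllithium addition to a cis-disubstituted butyrolactone and ionic hydrogenation.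

Key step: step 13

Remark on the chemistry: the SMILES is read as an all-cis oxolane (2R,3R,4R; aryl, hydroxymethyl and benzyl on one face), an inner (2R,3S)- and an outer (2S,3R)-trans-dihydrobenzofuran. Benzofuran atoms are numbered O1, C2, C3; "inner" is the benzofuran whose arene carries the oxolane. Aldehyde 11 is taken as commercial.

**Route**

Step 1
Reactants: 1 5-bromo-2-hydroxy-3-methoxybenzaldehyde
Product: 2 5-bromo-3-methoxy-2-(methoxymethoxy)benzaldehyde
Conditions: MOMCl, i-Pr2NEt, CH2Cl2, 0 °C → rt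
Reagents that add atoms: chloromethyl methyl ether, COCCl
Why: O-alkylation of the phenol gives a base-stable, acid-labile MOM ether that the key step later removes.

Step 2
Reactants: 2 5-bromo-3-methoxy-2-(methoxymethoxy)benzaldehyde
Product: 4 2-[5-bromo-3-methoxy-2-(methoxymethoxy)phenyl]acetonitrile, via vinylformamide 3 (not isolated)
Conditions: TosMIC, t-BuOK, DME, –50 °C; then MeOH, reflux
Reagents that add atoms: p-toluenesulfonylmethyl isocyanide (TosMIC), Cc1ccc(cc1)S(=O)(=O)C[N+]#[C-]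
Why: van Leusen reductive cyanation should homologate the aryl aldehyde by one carbon, methanol removing the formyl and sulfinate groups of 3.

Step 3
Reactants: 4 2-[5-bromo-3-methoxy-2-(methoxymethoxy)phenyl]acetonitrile
Product: 5 2-[5-bromo-3-methoxy-2-(methoxymethoxy)phenyl]acetic acid
Conditions: KOH, EtOH–H2O, reflux; cold dilute HCl to pH 3–4
Reagents that add atoms: potassium hydroxide, [K+].[OH-]; water, O
Why: basic nitrile hydrolysis should give the arylacetic acid, the MOM ether and aryl bromide being stable to hydroxide.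

Step 4
Reactants: 5 2-[5-bromo-3-methoxy-2-(methoxymethoxy)phenyl]acetic acid
Product: 6 2-[5-bromo-3-methoxy-2-(methoxymethoxy)phenyl]acetic pivalic anhydride
Conditions: PivCl, Et3N, THF, –20 °C; Et3N·HCl filtered off under argon, filtrate halved and used cold at once
Reagents that add atoms: pivaloyl chloride, CC(C)(C)C(=O)Cl
Why: mixed-anhydride formation by O-acylation of the triethylammonium carboxylate with pivaloyl chloride, one batch of the activated acid serving both enantiomeric auxiliaries.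

Step 5
Reactants: 6 2-[5-bromo-3-methoxy-2-(methoxymethoxy)phenyl]acetic pivalic anhydride; 7 (S)-4-benzyl-1,3-oxazolidin-2-one
Product: 8 (S)-4-benzyl-3-{2-[5-bromo-3-methoxy-2-(methoxymethoxy)phenyl]acetyl}-1,3-oxazolidin-2-one
Conditions: LiCl, Et3N, THF, –20 °C → rt
Reagents that add atoms: none
Why: mixed-anhydride N-acylation of the oxazolidinone under LiCl/Et3N activation, the hindered pivaloyl carbonyl directing attack to the arylacetyl carbonyl.

Step 6
Reactants: 6 2-[5-bromo-3-methoxy-2-(methoxymethoxy)phenyl]acetic pivalic anhydride; 9 (R)-4-benzyl-1,3-oxazolidin-2-one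
Product: 10 (R)-4-benzyl-3-{2-[5-bromo-3-methoxy-2-(methoxymethoxy)phenyl]acetyl}-1,3-oxazolidin-2-one
Conditions: LiCl, Et3N, THF, –20 °C → rt
Reagents that add atoms: none
Why: the same mixed-anhydride N-acylation with the second half of the solution of 6, giving the enantiomeric imide needed for the inner benzofuran.

Step 7
Reactants: 8 (S)-imide; 11 3-methoxy-4-(methoxymethoxy)benzaldehyde
Product: 13 (S)-4-benzyl-3-[(2S,3S)-2-[5-bromo-3-methoxy-2-(methoxymethoxy)phenyl]-3-hydroxy-3-[3-methoxy-4-(methoxymethoxy)phenyl]propanoyl]-1,3-oxazolidin-2-one, via boron enolate 12 (not isolated)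
Conditions: Bu2BOTf, i-Pr2NEt, CH2Cl2, –78 → 0 °C; 11, –78 → 0 °C; pH 7 buffer, MeOH, H2O2, 0 °C
Reagents that add atoms: none
Why: Evans syn-aldol through the Z-boron enolate and a Zimmerman–Traxler chair, the (S)-auxiliary setting the aryl-bearing carbon that becomes C3 (R) of the outer benzofuran; the carbinol centre is erased later.

Step 8
Reactants: 13 syn-aldol adduct
Product: 14 (1S,2R)-2-[5-bromo-3-methoxy-2-(methoxymethoxy)phenyl]-1-[3-methoxy-4-(methoxymethoxy)phenyl]propane-1,3-diol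
Conditions: LiBH4, THF, MeOH (1 equiv), 0 °C
Reagents that add atoms: none
Why: reductive cleavage of the imide to the primary alcohol without touching the aryl-bearing stereocentre; the auxiliary is recovered.

Step 9
Reactants: 14 (1S,2R)-diol
Product: 15 (4S,5R)-5-[5-bromo-3-methoxy-2-(methoxymethoxy)phenyl]-4-[3-methoxy-4-(methoxymethoxy)phenyl]-2,2-dimethyl-1,3-dioxane
Conditions: 2-methoxypropene, PPTS (cat.), CH2Cl2, 0 °C
Reagents that add atoms: 2-methoxypropene, COC(C)=C
Why: mild acetonide formation masks both hydroxyls toward butyllithium with a group that the key step removes together with the MOM ethers.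

Step 10
Reactants: 15 acetonide
Product: 17 3-methoxy-4-(methoxymethoxy)-5-{(4S,5R)-4-[3-methoxy-4-(methoxymethoxy)phenyl]-2,2-dimethyl-1,3-dioxan-5-yl}benzaldehyde, via aryllithium 16 (not isolated)
Conditions: n-BuLi, THF, –78 °C; DMF, –78 → 0 °C; H2O
Reagents that add atoms: N,N-dimethylformamide, CN(C)C=O
Why: bromine–lithium exchange is faster than any deprotonation at –78 °C, and formylation with DMF (Bouveault) gives the aldehyde.

Step 11
Reactants: 10 (R)-imide; 17 aldehyde
Product: 19 (R)-4-benzyl-3-[(2R,3R)-2-[5-bromo-3-methoxy-2-(methoxymethoxy)phenyl]-3-hydroxy-3-{3-methoxy-4-(methoxymethoxy)-5-[(4S,5R)-4-[3-methoxy-4-(methoxymethoxy)phenyl]-2,2-dimethyl-1,3-dioxan-5-yl]phenyl}propanoyl]-1,3-oxazolidin-2-one, via boron enolate 18 (not isolated)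
Conditions: Bu2BOTf, i-Pr2NEt, CH2Cl2, –78 → 0 °C; 17, –78 → 0 °C; pH 7 buffer, MeOH, H2O2, 0 °C
Reagents that add atoms: none
Why: second Evans syn-aldol, the (R)-auxiliary overriding the remote centres of 17 and setting the carbon that becomes C3 (S) of the inner benzofuran.

Step 12
Reactants: 19 syn-aldol adduct
Product: 20 (1R,2S)-2-[5-bromo-3-methoxy-2-(methoxymethoxy)phenyl]-1-{3-methoxy-4-(methoxymethoxy)-5-[(4S,5R)-4-[3-methoxy-4-(methoxymethoxy)phenyl]-2,2-dimethyl-1,3-dioxan-5-yl]phenyl}propane-1,3-diol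
Conditions: LiBH4, THF, MeOH (1 equiv), 0 °C
Reagents that add atoms: none
Why: reductive removal of the auxiliary as in step 8; acetonide, MOM ethers and aryl bromide are inert to LiBH4.

Step 13
Reactants: 20 (1R,2S)-diol
Product: 22 {(2R,3S)-5-bromo-2-[(2S,3R)-2-(4-hydroxy-3-methoxyphenyl)-3-(hydroxymethyl)-7-methoxy-2,3-dihydro-1-benzofuran-5-yl]-7-methoxy-2,3-dihydro-1-benzofuran-3-yl}methanol, via hexol 21 (not isolated)
Conditions: conc. aq. HCl (to 1 M), MeOH–THF 1:1, 0.01 M, rt → 40 °C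
Reagents that add atoms: none
Why: Acid cleaves the three MOM ethers and the acetonide to hexol 21, whose two benzylic carbinols ionise with loss of water to cations stabilised by the para oxygen (protonated para-quinone methides), and each cation is captured by the phenol oxygen on the aryl ring of the neighbouring carbon. The closest known reaction type is the acid-catalysed phenylcoumaran ring closure of 1-aryl-2-(2-hydroxyaryl)propane-1,3-diols, the β-5 ring closure of lignin chemistry. Both dihydrobenzofuran rings close in the 5-exo-trig mode, O1 adding to the cationic carbon C2 while the arene that carries the charge stays outside the new ring. The new stereocentres, C2 (R) of the inner ring and C2 (S) of the outer ring, are controlled by the adjacent C3 centres fixed in the two aldol steps: the aryl group should take the face opposite the C3 hydroxymethyl group, and because ionisation is reversible the trans isomers should also accumulate thermodynamically, so the carbinol configurations of 20 are of no consequence. The step needs capture by the right phenol in preference to the primary hydroxyls and to intermolecular arylation; the five-membered ring size (the hydroxyls could only form oxetanes) and high dilution should secure this.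

Step 14
Reactants: 22 bis-dihydrobenzofuran bromide
Product: 23 tris(tert-butyldimethylsilyl) ether of 22 (both CH2OH groups and the phenol silylated)
Conditions: TBSCl (4 equiv), imidazole, DMF, rt
Reagents that add atoms: tert-butyldimethylsilyl chloride, CC(C)(C)[Si](C)(C)Cl
Why: silylation of the two primary alcohols and the phenol gives fluoride-labile protection, so the acid-sensitive final product never meets acid or hydrogenolysis.

Step 15
Reactants: 24 4-bromo-2-methoxyphenol
Product: 25 (4-bromo-2-methoxyphenoxy)(tert-butyl)dimethylsilane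
Conditions: TBSCl, imidazole, DMF, rt
Reagents that add atoms: tert-butyldimethylsilyl chloride, CC(C)(C)[Si](C)(C)Cl
Why: phenol silylation allows Grignard formation from the aryl bromide.

Step 16
Reactants: 26 dimethyl malonate; 27 (R)-epichlorohydrin
Product: 28 methyl (1S,5R)-2-oxo-3-oxabicyclo[3.1.0]hexane-1-carboxylate
Conditions: NaOMe, MeOH, 0 °C → reflux
Reagents that add atoms: none
Why: malonate opens the epoxide at CH2, the alkoxide re-forms an epoxide with loss of chloride, 3-exo-tet cyclopropanation inverts the stereocentre and the alkoxide lactonises onto the cis ester, so both centres derive from the bought epichlorohydrin.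

Step 17
Reactants: 25 aryl bromide; 28 bicyclic lactone
Product: 30 methyl (3S,4R)-4-{[4-(tert-butyldimethylsilyloxy)-3-methoxyphenyl]methyl}-2-oxooxolane-3-carboxylate, via aryl Grignard reagent 29 (not isolated)
Conditions: Mg, THF, 40 °C; CuBr·SMe2 (10 mol%), 28, THF, –40 → –20 °C; 1 M HCl, 0 °C
Reagents that add atoms: none
Why: copper-catalysed homoconjugate addition of the aryl Grignard reagent to the CH2 of the doubly activated cyclopropane gives the benzyl lactone, and the acidic malonate-type centre C3 should settle trans to the benzyl group.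

Step 18
Reactants: 30 lactone ester
Product: 31 (3S,4R)-4-[(4-hydroxy-3-methoxyphenyl)methyl]-2-oxooxolane-3-carboxylic acid
Conditions: LiOH, THF–MeOH–H2O, rt; 1 M HCl to pH 2, 0 °C
Reagents that add atoms: lithium hydroxide, [Li+].[OH-]
Why: saponification (which also cleaves the aryl silyl ether) followed by spontaneous relactonisation on acidification gives the lactone acid, its epimerisable C3 again settling trans.

Step 19
Reactants: 31 lactone acid
Product: 33 (3R,4R)-3-(hydroxymethyl)-4-[(4-hydroxy-3-methoxyphenyl)methyl]oxolan-2-one, via dihydroxy acid 32 (not isolated)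
Conditions: LiBH4 (4 equiv), THF, 0 °C → rt; 2 M HCl, rt
Reagents that add atoms: none
Why: LiBH4 reduces the lactone carbonyl but not the lithium carboxylate, and the γ-hydroxy acid 32 lactonises through the other carboxyl; this ring switch turns the trans acid into the cis hydroxymethyl lactone without touching either stereocentre.

Step 20
Reactants: 33 cis-lactone diol
Product: 34 (3R,4R)-3-[(tert-butyldimethylsilyloxy)methyl]-4-{[4-(tert-butyldimethylsilyloxy)-3-methoxyphenyl]methyl}oxolan-2-one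
Conditions: TBSCl (2.5 equiv), imidazole, DMF, rt
Reagents that add atoms: tert-butyldimethylsilyl chloride, CC(C)(C)[Si](C)(C)Cl
Why: silylation of the phenol and the primary alcohol under non-epimerising conditions.

Step 21
Reactants: 23 tris-silylated aryl bromide; 34 cis-lactone
Product: 36 (3R,4R)-2-aryl-3-[(tert-butyldimethylsilyloxy)methyl]-4-{[4-(tert-butyldimethylsilyloxy)-3-methoxyphenyl]methyl}oxolan-2-ol (aryl = tris-silylated bis-dihydrobenzofuranyl of 23; anomeric mixture), via aryllithium 35 (not isolated)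
Conditions: n-BuLi, THF, –78 °C; 34 (1.3 equiv), –78 °C; aq. NH4Cl
Reagents that add atoms: none
Why: aryllithium addition to a γ-lactone stops at the lactol alkoxide at –78 °C, as in C-aryl glycoside synthesis; the hemiketal centre is not controlled and is erased in step 22.

Step 22
Reactants: 36 lactol
Product: 37 penta(tert-butyldimethylsilyl) ether of the target, (2R,3R,4R)-oxolane
Conditions: Et3SiH, BF3·OEt2, CH2Cl2, –78 → –50 °C
Reagents that add atoms: none
Why: ionic hydrogenation through the 2-aryl oxocarbenium ion, hydride arriving on the face opposite the two cis substituents at C3 and C4, so the aryl group ends cis to both (oxolane C2 = R, substrate control).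

Step 23
Reactants: 37 penta-silyl ether
Product: 38 target, {(2R,3R,4R)-2-{(2R,3S)-2-[(2S,3R)-2-(4-hydroxy-3-methoxyphenyl)-3-(hydroxymethyl)-7-methoxy-2,3-dihydro-1-benzofuran-5-yl]-3-(hydroxymethyl)-7-methoxy-2,3-dihydro-1-benzofuran-5-yl}-4-[(4-hydroxy-3-methoxyphenyl)methyl]oxolan-3-yl}methanol
Conditions: TBAF, AcOH (1:1), THF, 0 °C → rt
Reagents that add atoms: none
Why: buffered fluoride desilylation should free the three alcohols and two phenols under conditions that leave the benzylic ethers untouched.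

**Compound list**

1 | 5-bromo-2-hydroxy-3-methoxybenzaldehyde | COc1cc(Br)cc(C=O)c1O | starting material
2 | 5-bromo-3-methoxy-2-(methoxymethoxy)benzaldehyde | COCOc1c(OC)cc(Br)cc1C=O | intermediate
3 | N-{2-[5-bromo-3-methoxy-2-(methoxymethoxy)phenyl]-1-tosylvinyl}formamide (alkene geometry undefined) | COCOc1c(OC)cc(Br)cc1C=C(NC=O)S(=O)(=O)c1ccc(C)cc1 | intermediate
4 | 2-[5-bromo-3-methoxy-2-(methoxymethoxy)phenyl]acetonitrile | N#CCc1cc(Br)cc(OC)c1OCOC | intermediate
5 | 2-[5-bromo-3-methoxy-2-(methoxymethoxy)phenyl]acetic acid | OC(=O)Cc1cc(Br)cc(OC)c1OCOC | intermediate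
6 | 2-[5-bromo-3-methoxy-2-(methoxymethoxy)phenyl]acetic pivalic anhydride (mixed anhydride of 5 and pivalic acid) | COCOc1c(OC)cc(Br)cc1CC(=O)OC(=O)C(C)(C)C | intermediate
7 | (S)-4-benzyl-1,3-oxazolidin-2-one | O=C1N[C@@H](Cc2ccccc2)CO1 | starting material
8 | (S)-4-benzyl-3-{2-[5-bromo-3-methoxy-2-(methoxymethoxy)phenyl]acetyl}-1,3-oxazolidin-2-one | COCOc1c(OC)cc(Br)cc1CC(=O)N1[C@@H](Cc2ccccc2)COC1=O | intermediate
9 | (R)-4-benzyl-1,3-oxazolidin-2-one | O=C1N[C@H](Cc2ccccc2)CO1 | starting material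
10 | (R)-4-benzyl-3-{2-[5-bromo-3-methoxy-2-(methoxymethoxy)phenyl]acetyl}-1,3-oxazolidin-2-one | COCOc1c(OC)cc(Br)cc1CC(=O)N1[C@H](Cc2ccccc2)COC1=O | intermediate
11 | 3-methoxy-4-(methoxymethoxy)benzaldehyde | COCOc1ccc(C=O)cc1OC | starting material
12 | (Z)-dibutylboron enolate of 8 | CCCCB(CCCC)O/C(=C\c1cc(Br)cc(OC)c1OCOC)N1[C@@H](Cc2ccccc2)COC1=O | intermediate
13 | (S)-4-benzyl-3-[(2S,3S)-2-[5-bromo-3-methoxy-2-(methoxymethoxy)phenyl]-3-hydroxy-3-[3-methoxy-4-(methoxymethoxy)phenyl]propanoyl]-1,3-oxazolidin-2-one | COCOc1ccc(cc1OC)[C@@H](O)[C@H](c1cc(Br)cc(OC)c1OCOC)C(=O)N1[C@@H](Cc2ccccc2)COC1=O | intermediate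
14 | (1S,2R)-2-[5-bromo-3-methoxy-2-(methoxymethoxy)phenyl]-1-[3-methoxy-4-(methoxymethoxy)phenyl]propane-1,3-diol | COCOc1ccc(cc1OC)[C@@H](O)[C@H](c1cc(Br)cc(OC)c1OCOC)CO | intermediate
15 | (4S,5R)-5-[5-bromo-3-methoxy-2-(methoxymethoxy)phenyl]-4-[3-methoxy-4-(methoxymethoxy)phenyl]-2,2-dimethyl-1,3-dioxane | COCOc1ccc(cc1OC)[C@H]1OC(C)(C)OC[C@H]1c1cc(Br)cc(OC)c1OCOC | intermediate
16 | aryllithium from 15 (Li in place of Br) | COCOc1ccc(cc1OC)[C@H]1OC(C)(C)OC[C@H]1c1cc([Li])cc(OC)c1OCOC | intermediate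
17 | 3-methoxy-4-(methoxymethoxy)-5-{(4S,5R)-4-[3-methoxy-4-(methoxymethoxy)phenyl]-2,2-dimethyl-1,3-dioxan-5-yl}benzaldehyde | COCOc1ccc(cc1OC)[C@H]1OC(C)(C)OC[C@H]1c1cc(C=O)cc(OC)c1OCOC | intermediate
18 | (Z)-dibutylboron enolate of 10 | CCCCB(CCCC)O/C(=C\c1cc(Br)cc(OC)c1OCOC)N1[C@H](Cc2ccccc2)COC1=O | intermediate
19 | (R)-4-benzyl-3-[(2R,3R)-2-(bromoaryl)-3-hydroxy-3-(dioxanyl-aryl)propanoyl]-1,3-oxazolidin-2-one (full name in step 11) | COCOc1ccc(cc1OC)[C@H]1OC(C)(C)OC[C@H]1c1cc(cc(OC)c1OCOC)[C@H](O)[C@@H](c1cc(Br)cc(OC)c1OCOC)C(=O)N1[C@H](Cc2ccccc2)COC1=O | intermediate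
20 | (1R,2S)-diol from 19 (full name in step 12) | COCOc1ccc(cc1OC)[C@H]1OC(C)(C)OC[C@H]1c1cc(cc(OC)c1OCOC)[C@H](O)[C@@H](c1cc(Br)cc(OC)c1OCOC)CO | intermediate
21 | (1R,2S)-2-(5-bromo-2-hydroxy-3-methoxyphenyl)-1-{3-[(1S,2R)-1,3-dihydroxy-1-(4-hydroxy-3-methoxyphenyl)propan-2-yl]-4-hydroxy-5-methoxyphenyl}propane-1,3-diol | COc1cc(ccc1O)[C@@H](O)[C@H](c1cc(cc(OC)c1O)[C@H](O)[C@@H](c1cc(Br)cc(OC)c1O)CO)CO | intermediate
22 | {(2R,3S)-5-bromo-2-[(2S,3R)-2-(4-hydroxy-3-methoxyphenyl)-3-(hydroxymethyl)-7-methoxy-2,3-dihydro-1-benzofuran-5-yl]-7-methoxy-2,3-dihydro-1-benzofuran-3-yl}methanol | Brc1cc(OC)c2c(c1)[C@@H](CO)[C@H](c1cc(OC)c3c(c1)[C@H](CO)[C@@H](c1ccc(O)c(OC)c1)O3)O2 | intermediate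
23 | tris(tert-butyldimethylsilyl) ether of 22 | Brc1cc(OC)c2c(c1)[C@@H](CO[Si](C)(C)C(C)(C)C)[C@H](c1cc(OC)c3c(c1)[C@H](CO[Si](C)(C)C(C)(C)C)[C@@H](c1ccc(O[Si](C)(C)C(C)(C)C)c(OC)c1)O3)O2 | intermediate
24 | 4-bromo-2-methoxyphenol | COc1cc(Br)ccc1O | starting material
25 | (4-bromo-2-methoxyphenoxy)(tert-butyl)dimethylsilane | COc1cc(Br)ccc1O[Si](C)(C)C(C)(C)C | intermediate
26 | dimethyl malonate | COC(=O)CC(=O)OC | starting material
27 | (R)-epichlorohydrin | ClC[C@H]1CO1 | starting material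
28 | methyl (1S,5R)-2-oxo-3-oxabicyclo[3.1.0]hexane-1-carboxylate | COC(=O)[C@]12C[C@H]1COC2=O | intermediate
29 | [4-(tert-butyldimethylsilyloxy)-3-methoxyphenyl]magnesium bromide | COc1cc([Mg]Br)ccc1O[Si](C)(C)C(C)(C)C | intermediate
30 | methyl (3S,4R)-4-{[4-(tert-butyldimethylsilyloxy)-3-methoxyphenyl]methyl}-2-oxooxolane-3-carboxylate | COC(=O)[C@@H]1[C@@H](Cc2ccc(O[Si](C)(C)C(C)(C)C)c(OC)c2)COC1=O | intermediate
31 | (3S,4R)-4-[(4-hydroxy-3-methoxyphenyl)methyl]-2-oxooxolane-3-carboxylic acid | OC(=O)[C@@H]1[C@@H](Cc2ccc(O)c(OC)c2)COC1=O | intermediate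
32 | (2R,3R)-4-hydroxy-2-(hydroxymethyl)-3-[(4-hydroxy-3-methoxyphenyl)methyl]butanoic acid | OC[C@H](C(=O)O)[C@@H](Cc1ccc(O)c(OC)c1)CO | intermediate
33 | (3R,4R)-3-(hydroxymethyl)-4-[(4-hydroxy-3-methoxyphenyl)methyl]oxolan-2-one | OC[C@H]1[C@@H](Cc2ccc(O)c(OC)c2)COC1=O | intermediate
34 | (3R,4R)-3-[(tert-butyldimethylsilyloxy)methyl]-4-{[4-(tert-butyldimethylsilyloxy)-3-methoxyphenyl]methyl}oxolan-2-one | CC(C)(C)[Si](C)(C)OC[C@H]1[C@@H](Cc2ccc(O[Si](C)(C)C(C)(C)C)c(OC)c2)COC1=O | intermediate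
35 | aryllithium from 23 (Li in place of Br) | [Li]c1cc(OC)c2c(c1)[C@@H](CO[Si](C)(C)C(C)(C)C)[C@H](c1cc(OC)c3c(c1)[C@H](CO[Si](C)(C)C(C)(C)C)[C@@H](c1ccc(O[Si](C)(C)C(C)(C)C)c(OC)c1)O3)O2 | intermediate
36 | lactol, (3R,4R)-2-aryl-oxolan-2-ol (full name in step 21; anomeric mixture) | COc1cc(C[C@H]2COC(O)(c3cc(OC)c4c(c3)[C@@H](CO[Si](C)(C)C(C)(C)C)[C@H](c3cc(OC)c5c(c3)[C@H](CO[Si](C)(C)C(C)(C)C)[C@@H](c3ccc(O[Si](C)(C)C(C)(C)C)c(OC)c3)O5)O4)[C@H]2CO[Si](C)(C)C(C)(C)C)ccc1O[Si](C)(C)C(C)(C)C | intermediate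
37 | penta(tert-butyldimethylsilyl) ether of the target | COc1cc(C[C@H]2CO[C@@H](c3cc(OC)c4c(c3)[C@@H](CO[Si](C)(C)C(C)(C)C)[C@H](c3cc(OC)c5c(c3)[C@H](CO[Si](C)(C)C(C)(C)C)[C@@H](c3ccc(O[Si](C)(C)C(C)(C)C)c(OC)c3)O5)O4)[C@H]2CO[Si](C)(C)C(C)(C)C)ccc1O[Si](C)(C)C(C)(C)C | intermediate
38 | target (name in step 23) | COc1cc(C[C@H]2CO[C@@H](c3cc(OC)c4c(c3)[C@@H](CO)[C@H](c3cc(OC)c5c(c3)[C@H](CO)[C@@H](c3ccc(O)c(OC)c3)O5)O4)[C@H]2CO)ccc1O | target

**Step count and risks**

Total step count: 23. Longest linear sequence: 16 steps (steps 1–5, 7–14, 21–23).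

Three steps most likely to fail:

1. Step 13. Intermolecular arylation of the electron-rich phenols by the benzylic cations (oligomerisation), loss of formaldehyde from a cation to a stilbene, or incomplete equilibration to trans when two closures run together. Fallback: the rings are closed one at a time on substrates that hold a single ionisable carbinol, setting out from diol 14 and returning at 23. Diol 14 with HCl in MeOH–THF should give [(2S,3R)-5-bromo-2-(4-hydroxy-3-methoxyphenyl)-7-methoxy-2,3-dihydro-1-benzofuran-3-yl]methanol F1. TBSCl and imidazole give its bis-silyl ether F2, and n-BuLi then DMF give the 5-carbaldehyde F3. Boron enolate 18 adds to F3 to give the syn-aldol adduct F4, and LiBH4 gives the (1R,2S)-diol F5. HCl in MeOH–THF then removes the remaining MOM group (and the silyl ethers in part) and closes the inner ring, and silylation as in step 14 converges on 23.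

2. Step 22. Ionisation of the two dihydrobenzofuran benzylic ethers or of the product itself, leading to reductive ring opening or epimerisation at oxolane C2, or proton loss from the oxocarbenium ion with loss of the C3 configuration. Fallback without a cation, from lactol 36 back to 37: dehydration with MsCl and Et3N gives the 2,3-dihydrofuran (3R)-5-aryl-4-[(tert-butyldimethylsilyloxy)methyl]-3-{[4-(tert-butyldimethylsilyloxy)-3-methoxyphenyl]methyl}-2,3-dihydrofuran F6. Hydrogenation over Rh/Al2O3 in EtOAc should add both hydrogens to the face opposite the benzyl group and give all-cis 37.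

3. Step 19. Epimerisation at the carbon between the two carbonyl groups at the transient α-formyl carboxylate stage, or stalling of the reduction at an enolised lactone, either of which erodes the cis relationship. Fallback from ester 30 back to 34: Krapcho demethoxycarbonylation (LiCl, wet DMSO, 140 °C) gives (R)-4-{[4-(tert-butyldimethylsilyloxy)-3-methoxyphenyl]methyl}oxolan-2-one F7. Formylation (NaH, HCO2Et) gives the 3-(hydroxymethylidene) lactone F8, and TBSCl with imidazole gives its silyl enol ether F9. Hydrogenation (H2, Rh/Al2O3) from the face opposite the benzyl group should give cis-lactone 34.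

**Further compounds**

F1 | step 13 | [(2S,3R)-5-bromo-2-(4-hydroxy-3-methoxyphenyl)-7-methoxy-2,3-dihydro-1-benzofuran-3-yl]methanol | Brc1cc(OC)c2c(c1)[C@H](CO)[C@@H](c1ccc(O)c(OC)c1)O2
F2 | step 13 | bis(tert-butyldimethylsilyl) ether of F1 | Brc1cc(OC)c2c(c1)[C@H](CO[Si](C)(C)C(C)(C)C)[C@@H](c1ccc(O[Si](C)(C)C(C)(C)C)c(OC)c1)O2
F3 | step 13 | (2S,3R)-2-[4-(tert-butyldimethylsilyloxy)-3-methoxyphenyl]-3-[(tert-butyldimethylsilyloxy)methyl]-7-methoxy-2,3-dihydro-1-benzofuran-5-carbaldehyde | O=Cc1cc(OC)c2c(c1)[C@H](CO[Si](C)(C)C(C)(C)C)[C@@H](c1ccc(O[Si](C)(C)C(C)(C)C)c(OC)c1)O2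
F4 | step 13 | (2R,3R)-syn-aldol adduct of F3 and imide 10 | O[C@@H](c1cc(OC)c2c(c1)[C@H](CO[Si](C)(C)C(C)(C)C)[C@@H](c1ccc(O[Si](C)(C)C(C)(C)C)c(OC)c1)O2)[C@@H](c1cc(Br)cc(OC)c1OCOC)C(=O)N1[C@H](Cc2ccccc2)COC1=O
F5 | step 13 | (1R,2S)-propane-1,3-diol from F4 | O[C@@H](c1cc(OC)c2c(c1)[C@H](CO[Si](C)(C)C(C)(C)C)[C@@H](c1ccc(O[Si](C)(C)C(C)(C)C)c(OC)c1)O2)[C@@H](c1cc(Br)cc(OC)c1OCOC)CO
F6 | step 22 | (3R)-5-aryl-4-[(tert-butyldimethylsilyloxy)methyl]-3-{[4-(tert-butyldimethylsilyloxy)-3-methoxyphenyl]methyl}-2,3-dihydrofuran | COc1cc(C[C@H]2COC(c3cc(OC)c4c(c3)[C@@H](CO[Si](C)(C)C(C)(C)C)[C@H](c3cc(OC)c5c(c3)[C@H](CO[Si](C)(C)C(C)(C)C)[C@@H](c3ccc(O[Si](C)(C)C(C)(C)C)c(OC)c3)O5)O4)=C2CO[Si](C)(C)C(C)(C)C)ccc1O[Si](C)(C)C(C)(C)C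
F7 | step 19 | (R)-4-{[4-(tert-butyldimethylsilyloxy)-3-methoxyphenyl]methyl}oxolan-2-one | O=C1C[C@@H](Cc2ccc(O[Si](C)(C)C(C)(C)C)c(OC)c2)CO1
F8 | step 19 | (R)-3-(hydroxymethylidene)-4-{[4-(tert-butyldimethylsilyloxy)-3-methoxyphenyl]methyl}oxolan-2-one | O=C1OC[C@H](Cc2ccc(O[Si](C)(C)C(C)(C)C)c(OC)c2)C1=CO
F9 | step 19 | O-tert-butyldimethylsilyl enol ether of F8 | O=C1OC[C@H](Cc2ccc(O[Si](C)(C)C(C)(C)C)c(OC)c2)C1=CO[Si](C)(C)C(C)(C)C
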